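**Retrosynthetic overview**
- Target: (2S,4R)-2-heptadecyl-4-hydroxy-2,3,4,6,7,8-hexahydro-5H-chromen-5-one; ring A is the dihydropyran (O1, C2, C3, C4, C4a, C8a), ring B the carbocycle (C4a, C5, C6, C7, C8, C8a).
- Enabling feature: ring B is the enol ether of a cyclohexane-1,3-dione, so C5 (C=O) and C8a (O-bearing enol carbon) are two acyl-level carbons held 1,3 on C4a and bridged only by the methylenes C6–C7–C8. A 6-iodo-3,4-dihydro-2H-pyran-5-carboxylate already holds C5–C4a–C8a at the right oxidation levels (ester and iodo enol ether).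
- Key disconnection: C8–C8a (Negishi coupling) and C5–C6 (Dieckmann condensation), both made in one flask from the monocyclic iodo ester and (4-ethoxy-4-oxobutyl)zinc bromide. This C6–C7–C8 unit is nucleophilic at both ends, and its extra ester is removed afterwards.
- Ring A is built first: C2 by an asymmetric vinylogous Mukaiyama aldol of octadecanal, the pyranone by amide-acetal cyclocondensation, C4 by a cis-selective Luche reduction, and the C8a–I bond by ester-directed lithiation.
- Order of ring formation: ring A (step 2), then ring B (step 6); dealkoxycarbonylation and desilylation finish the route.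

Key step: step 6

Assumption: the Ti(OiPr)4/(R)-BINOL catalyst is taken to direct the diene to the Re face of octadecanal, which gives the 5S alcohol; if the sense proves opposite, (S)-BINOL is used.

**Step 1**
Reactants: 1 octadecanal; 2 1-methoxy-1,3-bis(trimethylsilyloxy)buta-1,3-diene
Product: 3 methyl (5S)-5-hydroxy-3-oxodocosanoate
Conditions: Ti(OiPr)4 (10 mol%), (R)-BINOL (10 mol%), 4 Å MS, THF, −78 °C → rt; then 1 M HCl, THF, 0 °C
Reagents that add atoms: none
Why: Catalytic asymmetric vinylogous Mukaiyama aldol addition, in which the γ-carbon of the bis-silyl dienolate 2 adds to the Re face of the Ti–BINOL-bound aldehyde to set the carbinol centre as 5S (the later C2), and acid work-up cleaves both silyl groups to give the δ-hydroxy β-keto ester.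

**Step 2**
Reactants: 3 methyl (5S)-5-hydroxy-3-oxodocosanoate
Product: 5 methyl (2S)-2-heptadecyl-4-oxo-3,4-dihydro-2H-pyran-5-carboxylate, via enaminone 4 (not isolated)
Conditions: Me2NCH(OMe)2, toluene, rt; then AcOH, 40 °C
Reagents that add atoms: N,N-dimethylformamide dimethyl acetal, COC(OC)N(C)C
Why: Condensation of the amide acetal at the doubly activated C2 methylene gives the enaminone, whose 5-hydroxyl then adds 6-endo to the aminomethylidene carbon and expels dimethylamine (oxa-conjugate addition–elimination, a known route from δ-hydroxy β-keto esters to 2,3-dihydro-4H-pyran-4-ones), closing ring A without touching the stereocentre.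

**Step 3**
Reactants: 5 methyl (2S)-2-heptadecyl-4-oxo-3,4-dihydro-2H-pyran-5-carboxylate
Product: 6 methyl (2S,4R)-2-heptadecyl-4-hydroxy-3,4-dihydro-2H-pyran-5-carboxylate
Conditions: NaBH4, CeCl3·7H2O, MeOH/THF (1:1), −78 → −40 °C
Reagents that add atoms: none
Why: Luche reduction, in which the cerium-modified borohydride adds 1,2 to the C4 ketone from the pseudo-axial direction of the half-chair that holds the C2 heptadecyl group pseudo-equatorial, so the new alcohol should be cis to C2 (4R) while the push–pull C5=C6 bond and the ester stay intact.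

**Step 4**
Reactants: 6 methyl (2S,4R)-2-heptadecyl-4-hydroxy-3,4-dihydro-2H-pyran-5-carboxylate
Product: 7 methyl (2S,4R)-4-[(tert-butyldimethylsilyl)oxy]-2-heptadecyl-3,4-dihydro-2H-pyran-5-carboxylate
Conditions: TBSCl, imidazole, DMF, rt
Reagents that add atoms: tert-butyldimethylsilyl chloride, CC(C)(C)[Si](C)(C)Cl
Why: Imidazole-promoted silylation of the secondary allylic alcohol masks the acidic O–H before the strong-base step and protects C4–O during the later thermal dealkoxycarbonylation; no stereocentre is affected.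

**Step 5**
Reactants: 7 methyl (2S,4R)-4-[(tert-butyldimethylsilyl)oxy]-2-heptadecyl-3,4-dihydro-2H-pyran-5-carboxylate
Product: 9 methyl (2S,4R)-4-[(tert-butyldimethylsilyl)oxy]-2-heptadecyl-6-iodo-3,4-dihydro-2H-pyran-5-carboxylate, via vinyllithium 8 (not isolated)
Conditions: LiN(iPr)2, THF, −78 °C; then I2, THF, −78 °C
Reagents that add atoms: iodine, II
Why: Ester-directed β-lithiation of a β-alkoxyacrylate, in which the amide base removes the C6 vinylic hydrogen (acidified by the ring oxygen and held by chelation to the C5 ester carbonyl), and iodinolysis of the vinyllithium gives the alkenyl iodide with both stereocentres untouched.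

**Step 6**
Reactants: 9 methyl (2S,4R)-4-[(tert-butyldimethylsilyl)oxy]-2-heptadecyl-6-iodo-3,4-dihydro-2H-pyran-5-carboxylate; 10 (4-ethoxy-4-oxobutyl)zinc bromide
Product: 12 ethyl (2S,4R)-4-[(tert-butyldimethylsilyl)oxy]-2-heptadecyl-5-oxo-3,4,5,6,7,8-hexahydro-2H-chromene-6-carboxylate, via coupled diester 11 (not isolated)
Conditions: 10 (0.5 M in THF, 1.5 equiv), Pd(OAc)2 (3 mol%), SPhos (6 mol%), THF, rt; then KOtBu (4 equiv), THF, −20 → 0 °C; aq. NH4Cl
Reagents that add atoms: none
Why: Zerovalent palladium (from Pd(OAc)2/SPhos) inserts into the C8a–I bond of 9, and transmetalation with the sp3 zinc carbon of 10 followed by reductive elimination forges C8–C8a (Negishi coupling of a functionalised alkylzinc halide with an alkenyl iodide) to give 11; KOtBu then enolises the butanoate arm, whose α-carbon (C6) attacks the C5 methyl ester and expels methoxide to forge C5–C6 (Dieckmann condensation), so the two events together are a [3+3] annulation of the C6–C7–C8 unit onto the C5–C4a–C8a unit. Ring B is closed in the second event by 6-exo-trig attack of the ester enolate on the exocyclic ester carbonyl, and the C4a=C8a enol-ether bond is never disturbed, so the vinylogous ester of the target emerges directly. No stereocentre of the target is created: C2 and C4 are carried through, and the new C6 centre (epimers and enol) is left uncontrolled because step 7 erases it. Chemoselectivity in the first event rests on the iodide being the only carbon–halogen bond and on the tolerance of alkylzinc halides for esters and silyl ethers; in the second event the C5 ester is the only acyl group the enolate can reach through a six-membered transition state, and deprotonation of the β-keto ester product pulls the equilibrium (the excess base first takes up the zinc salts). The competing reversible deprotonation at C8 is unproductive, and β-loss of the C4 silyloxy group from that dienolate should be slow because the pseudo-equatorial C4–O bond lies near the nodal plane of the π system and the temperature is held at or below 0 °C.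

**Step 7**
Reactants: 12 ethyl (2S,4R)-4-[(tert-butyldimethylsilyl)oxy]-2-heptadecyl-5-oxo-3,4,5,6,7,8-hexahydro-2H-chromene-6-carboxylate
Product: 13 (2S,4R)-4-[(tert-butyldimethylsilyl)oxy]-2-heptadecyl-2,3,4,6,7,8-hexahydro-5H-chromen-5-one
Conditions: LiCl, H2O, DMSO, 130 °C
Reagents that add atoms: none
Why: Krapcho dealkoxycarbonylation, in which the β-keto ester loses its ethoxycarbonyl group (ester cleavage and decarboxylation through the enol) under neutral conditions that should spare the silyl ether and the vinylogous ester, and which erases the uncontrolled C6 centre.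

**Step 8**
Reactants: 13 (2S,4R)-4-[(tert-butyldimethylsilyl)oxy]-2-heptadecyl-2,3,4,6,7,8-hexahydro-5H-chromen-5-one
Product: 14 (2S,4R)-2-heptadecyl-4-hydroxy-2,3,4,6,7,8-hexahydro-5H-chromen-5-one
Conditions: TBAF, AcOH, THF, 0 °C → rt
Reagents that add atoms: none
Why: Fluoride-mediated desilylation, buffered with acetic acid so that the allylic C4 alcohol next to the vinylogous ester is neither ionised nor epimerised, should release the target with the 2S,4R configuration set in steps 1 and 3.

**Compound list**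
1 | octadecanal | CCCCCCCCCCCCCCCCCC=O | starting material
2 | 1-methoxy-1,3-bis(trimethylsilyloxy)buta-1,3-diene | COC(O[Si](C)(C)C)=CC(=C)O[Si](C)(C)C | starting material
3 | methyl (5S)-5-hydroxy-3-oxodocosanoate | CCCCCCCCCCCCCCCCC[C@H](O)CC(=O)CC(=O)OC | intermediate
4 | methyl (5S)-2-[(dimethylamino)methylidene]-5-hydroxy-3-oxodocosanoate (formed in the flask, not isolated) | CCCCCCCCCCCCCCCCC[C@H](O)CC(=O)C(=CN(C)C)C(=O)OC | intermediate
5 | methyl (2S)-2-heptadecyl-4-oxo-3,4-dihydro-2H-pyran-5-carboxylate | CCCCCCCCCCCCCCCCC[C@H]1CC(=O)C(C(=O)OC)=CO1 | intermediate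
6 | methyl (2S,4R)-2-heptadecyl-4-hydroxy-3,4-dihydro-2H-pyran-5-carboxylate | CCCCCCCCCCCCCCCCC[C@H]1C[C@@H](O)C(C(=O)OC)=CO1 | intermediate
7 | methyl (2S,4R)-4-[(tert-butyldimethylsilyl)oxy]-2-heptadecyl-3,4-dihydro-2H-pyran-5-carboxylate | CCCCCCCCCCCCCCCCC[C@H]1C[C@@H](O[Si](C)(C)C(C)(C)C)C(C(=O)OC)=CO1 | intermediate
8 | methyl (2S,4R)-4-[(tert-butyldimethylsilyl)oxy]-2-heptadecyl-6-lithio-3,4-dihydro-2H-pyran-5-carboxylate (formed in the flask, not isolated) | CCCCCCCCCCCCCCCCC[C@H]1C[C@@H](O[Si](C)(C)C(C)(C)C)C(C(=O)OC)=C([Li])O1 | intermediate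
9 | methyl (2S,4R)-4-[(tert-butyldimethylsilyl)oxy]-2-heptadecyl-6-iodo-3,4-dihydro-2H-pyran-5-carboxylate | CCCCCCCCCCCCCCCCC[C@H]1C[C@@H](O[Si](C)(C)C(C)(C)C)C(C(=O)OC)=C(I)O1 | intermediate
10 | (4-ethoxy-4-oxobutyl)zinc bromide | CCOC(=O)CCC[Zn]Br | starting material
11 | methyl (2S,4R)-4-[(tert-butyldimethylsilyl)oxy]-6-(4-ethoxy-4-oxobutyl)-2-heptadecyl-3,4-dihydro-2H-pyran-5-carboxylate (formed in the flask, not isolated) | CCCCCCCCCCCCCCCCC[C@H]1C[C@@H](O[Si](C)(C)C(C)(C)C)C(C(=O)OC)=C(CCCC(=O)OCC)O1 | intermediate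
12 | ethyl (2S,4R)-4-[(tert-butyldimethylsilyl)oxy]-2-heptadecyl-5-oxo-3,4,5,6,7,8-hexahydro-2H-chromene-6-carboxylate (C6 epimers, partly enolised) | CCCCCCCCCCCCCCCCC[C@H]1C[C@@H](O[Si](C)(C)C(C)(C)C)C2=C(CCC(C(=O)OCC)C2=O)O1 | intermediate
13 | (2S,4R)-4-[(tert-butyldimethylsilyl)oxy]-2-heptadecyl-2,3,4,6,7,8-hexahydro-5H-chromen-5-one | CCCCCCCCCCCCCCCCC[C@H]1C[C@@H](O[Si](C)(C)C(C)(C)C)C2=C(CCCC2=O)O1 | intermediate
14 | (2S,4R)-2-heptadecyl-4-hydroxy-2,3,4,6,7,8-hexahydro-5H-chromen-5-one | CCCCCCCCCCCCCCCCC[C@H]1C[C@@H](O)C2=C(CCCC2=O)O1 | target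

**Step count and risks**
Total step count: 8. Longest linear sequence: 8 steps (1 → 14).

Steps most likely to fail:

1. Step 6 (key step). What may go wrong: deprotonation at C8 of the coupled diester instead of at the butanoate α-carbon, followed by vinylogous β-elimination of the C4 silyloxy group, or a stalled Claisen closure on the deactivated push–pull ester. The fallback avoids enolate chemistry; it sets out from 9 and comes back at 13.
   - Stille coupling of 9 with allyltributylstannane (Pd(PPh3)4, CuI, DMF) should give methyl (2S,4R)-6-allyl-4-[(tert-butyldimethylsilyl)oxy]-2-heptadecyl-3,4-dihydro-2H-pyran-5-carboxylate F1.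
   - Hydroboration of the terminal alkene with 9-BBN should give the alkylborane methyl (2S,4R)-6-[3-(9-borabicyclo[3.3.1]nonan-9-yl)propyl]-4-[(tert-butyldimethylsilyl)oxy]-2-heptadecyl-3,4-dihydro-2H-pyran-5-carboxylate F2, which is not isolated.
   - Cleavage of F2 with I2/NaOMe should give the primary iodide methyl (2S,4R)-4-[(tert-butyldimethylsilyl)oxy]-2-heptadecyl-6-(3-iodopropyl)-3,4-dihydro-2H-pyran-5-carboxylate F3.
   - Iodine–lithium exchange with t-BuLi at −100 °C then lets the primary alkyllithium acylate itself on the C5 ester (Parham-type cycloacylation), which should give 13 directly, with no carboxylate left to remove.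

2. Step 5. What may go wrong: attack of the amide base on the ester, or self-condensation and decomposition of the α-alkoxyvinyllithium before iodinolysis. The fallback puts the C6 leaving group in place while ring A is built; it sets out from 3 and comes back at 12 by way of 11.
   - CS2, K2CO3 and MeI in DMF should convert 3 into the open-chain ketene dithioacetal methyl (5S)-2-[bis(methylsulfanyl)methylidene]-5-hydroxy-3-oxodocosanoate F4 (not isolated).
   - The 5-hydroxyl of F4 displaces one methylsulfanyl group to give methyl (2S)-2-heptadecyl-6-(methylsulfanyl)-4-oxo-3,4-dihydro-2H-pyran-5-carboxylate F5.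
   - Luche reduction as in step 3 should give methyl (2S,4R)-2-heptadecyl-4-hydroxy-6-(methylsulfanyl)-3,4-dihydro-2H-pyran-5-carboxylate F6.
   - Silylation as in step 4 should give methyl (2S,4R)-4-[(tert-butyldimethylsilyl)oxy]-2-heptadecyl-6-(methylsulfanyl)-3,4-dihydro-2H-pyran-5-carboxylate F7.
   - The alkenyl methyl sulfide F7 is coupled with 10 under Pd(OAc)2/SPhos (Negishi-type C–S coupling of an unsaturated thioether) to form 11 in the flask, and KOtBu closes it to 12.

3. Step 3. What may go wrong: hydride delivery to C6 (conjugate reduction of the doubly activated enol ether) or poor facial selectivity at C4. The fallback reduces the ketone before the ester is present; it sets out from 1 and comes back at 7.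
   - Ti(OiPr)4/BINOL-catalysed Mukaiyama aldol of 1 with trans-1-methoxy-3-(trimethylsilyloxy)buta-1,3-diene and ring closure with TFA (formal hetero-Diels–Alder reaction; BINOL antipode chosen for the 2S product) should give (2S)-2-heptadecyl-2,3-dihydro-4H-pyran-4-one F8.
   - Luche reduction of this simple enone should give the cis alcohol (2S,4R)-2-heptadecyl-3,4-dihydro-2H-pyran-4-ol F9.
   - Silylation (TBSCl, imidazole) should give tert-butyl{[(2S,4R)-2-heptadecyl-3,4-dihydro-2H-pyran-4-yl]oxy}dimethylsilane F10.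
   - C5 acylation of the enol ether with trichloroacetyl chloride and pyridine should give 2,2,2-trichloro-1-[(2S,4R)-4-[(tert-butyldimethylsilyl)oxy]-2-heptadecyl-3,4-dihydro-2H-pyran-5-yl]ethan-1-one F11.
   - Haloform-type methanolysis (NaOMe, MeOH) should give 7.

**Further compounds**
F1 | step 6 | methyl (2S,4R)-6-allyl-4-[(tert-butyldimethylsilyl)oxy]-2-heptadecyl-3,4-dihydro-2H-pyran-5-carboxylate | CCCCCCCCCCCCCCCCC[C@H]1C[C@@H](O[Si](C)(C)C(C)(C)C)C(C(=O)OC)=C(CC=C)O1
F2 | step 6 | methyl (2S,4R)-6-[3-(9-borabicyclo[3.3.1]nonan-9-yl)propyl]-4-[(tert-butyldimethylsilyl)oxy]-2-heptadecyl-3,4-dihydro-2H-pyran-5-carboxylate | CCCCCCCCCCCCCCCCC[C@H]1C[C@@H](O[Si](C)(C)C(C)(C)C)C(C(=O)OC)=C(CCCB2C3CCCC2CCC3)O1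
F3 | step 6 | methyl (2S,4R)-4-[(tert-butyldimethylsilyl)oxy]-2-heptadecyl-6-(3-iodopropyl)-3,4-dihydro-2H-pyran-5-carboxylate | CCCCCCCCCCCCCCCCC[C@H]1C[C@@H](O[Si](C)(C)C(C)(C)C)C(C(=O)OC)=C(CCCI)O1
F4 | step 5 | methyl (5S)-2-[bis(methylsulfanyl)methylidene]-5-hydroxy-3-oxodocosanoate | CCCCCCCCCCCCCCCCC[C@H](O)CC(=O)C(=C(SC)SC)C(=O)OC
F5 | step 5 | methyl (2S)-2-heptadecyl-6-(methylsulfanyl)-4-oxo-3,4-dihydro-2H-pyran-5-carboxylate | CCCCCCCCCCCCCCCCC[C@H]1CC(=O)C(C(=O)OC)=C(SC)O1
F6 | step 5 | methyl (2S,4R)-2-heptadecyl-4-hydroxy-6-(methylsulfanyl)-3,4-dihydro-2H-pyran-5-carboxylate | CCCCCCCCCCCCCCCCC[C@H]1C[C@@H](O)C(C(=O)OC)=C(SC)O1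
F7 | step 5 | methyl (2S,4R)-4-[(tert-butyldimethylsilyl)oxy]-2-heptadecyl-6-(methylsulfanyl)-3,4-dihydro-2H-pyran-5-carboxylate | CCCCCCCCCCCCCCCCC[C@H]1C[C@@H](O[Si](C)(C)C(C)(C)C)C(C(=O)OC)=C(SC)O1
F8 | step 3 | (2S)-2-heptadecyl-2,3-dihydro-4H-pyran-4-one | CCCCCCCCCCCCCCCCC[C@H]1CC(=O)C=CO1
F9 | step 3 | (2S,4R)-2-heptadecyl-3,4-dihydro-2H-pyran-4-ol | CCCCCCCCCCCCCCCCC[C@H]1C[C@@H](O)C=CO1
F10 | step 3 | tert-butyl{[(2S,4R)-2-heptadecyl-3,4-dihydro-2H-pyran-4-yl]oxy}dimethylsilane | CCCCCCCCCCCCCCCCC[C@H]1C[C@@H](O[Si](C)(C)C(C)(C)C)C=CO1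
F11 | step 3 | 2,2,2-trichloro-1-[(2S,4R)-4-[(tert-butyldimethylsilyl)oxy]-2-heptadecyl-3,4-dihydro-2H-pyran-5-yl]ethan-1-one | CCCCCCCCCCCCCCCCC[C@H]1C[C@@H](O[Si](C)(C)C(C)(C)C)C(C(=O)C(Cl)(Cl)Cl)=CO1
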